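**Retrosynthetic overview**

1. Target 19 comes from the fully protected bis-flavan 17 by desilylation and hydrogenolysis. Both flavan units are (2R,3R,4S) and both are built from one acyclic aldehyde, 11.
2. Key disconnection: in the upper unit the C4–O(ether) bond and the C4–C4a bond are cut together. Aldehyde 11 (its CHO carbon is the future C4) and the lower unit as its 3-O-trimethylsilyl ether 15 give an oxocarbenium ion, which ring A attacks to close pyran ring C.
3. Enabling feature: ring A of the upper unit is oxygenated at C7, C8 and C8a, so C4a (ortho to the pyran oxygen O1, para to O7) is a strong π-nucleophile six atoms from C4. C4 itself bears an oxygen, so it can be made as an oxocarbenium carbon whose oxygen is O3 of the lower unit.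
4. Aldehyde 11: C2 and C3 come from a cis-glycidate (catalytic asymmetric epoxidation of a (Z)-cinnamate), opened with inversion at the benzylic carbon by 2,3-bis(benzyloxy)phenol (O1–C2 bond).
5. Order of ring formation: rings A and B are bought as arenes; ring C of the lower unit is closed first (step 8, same aldehyde with benzyloxytrimethylsilane); ring C of the upper unit is closed last (step 11).

Key step: step 11

Assumption: ring letters follow flavan usage (A = benzo ring, B = 4-hydroxyphenyl ring, C = pyran ring); "upper unit" is the flavan whose C4 carries the inter-unit ether oxygen, "lower unit" the one etherified at O3; compounds 1, 5 and 6 are taken as commercially available.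

**Route**

Step 1
Reactants: 1 2,3-dihydroxybenzaldehyde
Product: 2 2,3-bis(benzyloxy)benzaldehyde
Conditions: BnBr, K2CO3, DMF, 60 °C
Reagents that add atoms: benzyl bromide, BrCc1ccccc1
Why: Williamson etherification of both phenols; no stereocenter is involved.

Step 2
Reactants: 2 2,3-bis(benzyloxy)benzaldehyde
Product: 4 2,3-bis(benzyloxy)phenol, via 2,3-bis(benzyloxy)phenyl formate 3 (not isolated)
Conditions: mCPBA, CH2Cl2, rt; then K2CO3 (cat.), MeOH, rt
Reagents that add atoms: 3-chloroperoxybenzoic acid (mCPBA), OOC(=O)c1cccc(Cl)c1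
Why: Baeyer–Villiger oxidation of an electron-rich ortho-alkoxybenzaldehyde proceeds by aryl migration to the formate, which methanolysis should convert into the phenol.

Step 3
Reactants: 5 4-(benzyloxy)benzaldehyde; 6 ethyl 2-[bis(2-methylphenoxy)phosphoryl]acetate
Product: 7 ethyl (2Z)-3-[4-(benzyloxy)phenyl]prop-2-enoate
Conditions: NaH, THF, −78 to 0 °C
Reagents that add atoms: none
Why: Ando variant of the Horner–Wadsworth–Emmons olefination, in which the diaryl phosphonate should give the (Z)-enoate under kinetic control; any (E)-isomer is removed by chromatography.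

Step 4
Reactants: 7 ethyl (2Z)-3-[4-(benzyloxy)phenyl]prop-2-enoate
Product: 8 ethyl (2S,3S)-3-[4-(benzyloxy)phenyl]oxirane-2-carboxylate (cis-epoxide)
Conditions: (S,S)-Mn(salen)Cl (5 mol %; salen = N,N'-bis(3,5-di-tert-butylsalicylidene)cyclohexane-1,2-diaminate), 4-phenylpyridine N-oxide, aq NaOCl (pH 11), CH2Cl2, 0 °C
Reagents that add atoms: sodium hypochlorite, [Na+].[O-]Cl
Why: Jacobsen–Katsuki epoxidation of a cis-cinnamate ester, in which the chiral manganese oxo species transfers oxygen to one enantioface and so sets both stereocenters (2S,3S) under catalyst control; the catalyst enantiomer is chosen by analogy with cis-cinnamates, and minor trans-epoxide is removed by chromatography.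

Step 5
Reactants: 8 ethyl (2S,3S)-3-[4-(benzyloxy)phenyl]oxirane-2-carboxylate; 4 2,3-bis(benzyloxy)phenol
Product: 9 ethyl (2S,3R)-3-[2,3-bis(benzyloxy)phenoxy]-3-[4-(benzyloxy)phenyl]-2-hydroxypropanoate
Conditions: Cs2CO3 (0.3 equiv), DMF, 50 °C
Reagents that add atoms: none
Why: Base-mediated SN2 opening of the 3-arylglycidate at the benzylic carbon by the phenoxide should give the threo hydroxy ether with inversion at C3 (3R) and C2 untouched; this forms the future O1–C2 bond.

Step 6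
Reactants: 9 ethyl (2S,3R)-3-[2,3-bis(benzyloxy)phenoxy]-3-[4-(benzyloxy)phenyl]-2-hydroxypropanoate
Product: 10 ethyl (2S,3R)-3-[2,3-bis(benzyloxy)phenoxy]-3-[4-(benzyloxy)phenyl]-2-[(tert-butyldimethylsilyl)oxy]propanoate
Conditions: TBSOTf, 2,6-lutidine, CH2Cl2, 0 °C
Reagents that add atoms: tert-butyldimethylsilyl triflate, CC(C)(C)[Si](C)(C)OS(=O)(=O)C(F)(F)F
Why: Silylation of the secondary alcohol; the TBS ether is non-participating and too hindered to enter the later silyl-acetal chemistry, and no stereocenter is touched.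

Step 7
Reactants: 10 ethyl (2S,3R)-3-[2,3-bis(benzyloxy)phenoxy]-3-[4-(benzyloxy)phenyl]-2-[(tert-butyldimethylsilyl)oxy]propanoate
Product: 11 (2S,3R)-3-[2,3-bis(benzyloxy)phenoxy]-3-[4-(benzyloxy)phenyl]-2-[(tert-butyldimethylsilyl)oxy]propanal
Conditions: iBu2AlH, CH2Cl2, −78 °C; aq potassium sodium tartrate
Reagents that add atoms: none
Why: Partial reduction of an α-silyloxy ester stops at the aldehyde because the tetrahedral aluminium hemiacetal is stable at −78 °C; the aldehyde is used at once so that the α-stereocenter is not epimerized.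

Step 8
Reactants: 11 (2S,3R)-3-[2,3-bis(benzyloxy)phenoxy]-3-[4-(benzyloxy)phenyl]-2-[(tert-butyldimethylsilyl)oxy]propanal
Product: 13 (2R,3R,4S)-4,7,8-tris(benzyloxy)-2-[4-(benzyloxy)phenyl]-3-[(tert-butyldimethylsilyl)oxy]chromane, via O-benzyl oxocarbenium triflate 12 (not isolated)
Conditions: BnOSiMe3, TMSOTf (1.1 equiv), 2,6-di-tert-butyl-4-methylpyridine, CH2Cl2, −78 to −40 °C
Reagents that add atoms: benzyloxytrimethylsilane, C[Si](C)(C)OCc1ccccc1
Why: Proposed new method: the same tandem as in step 11 with the simplest partner; TMSOTf should convert 11 and the alkoxysilane into the O-benzyl oxocarbenium ion 12, which the tethered ring A attacks at C4a in a chair-like Friedel–Crafts closure (closest known types: the silyl-modified Sakurai reaction and acetal-initiated Friedel–Crafts cyclizations), and C4 should be set trans to the axial 3-silyloxy group (4S) for the reasons given under step 11.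

Step 9
Reactants: 13 (2R,3R,4S)-4,7,8-tris(benzyloxy)-2-[4-(benzyloxy)phenyl]-3-[(tert-butyldimethylsilyl)oxy]chromane
Product: 14 (2R,3R,4S)-4,7,8-tris(benzyloxy)-2-[4-(benzyloxy)phenyl]chroman-3-ol
Conditions: Bu4NF, AcOH, THF, rt to 40 °C
Reagents that add atoms: none
Why: Fluoride desilylation under buffered conditions should leave the benzyl ethers, the benzylic C4 ether and all three stereocenters untouched.

Step 10
Reactants: 14 (2R,3R,4S)-4,7,8-tris(benzyloxy)-2-[4-(benzyloxy)phenyl]chroman-3-ol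
Product: 15 (2R,3R,4S)-4,7,8-tris(benzyloxy)-2-[4-(benzyloxy)phenyl]-3-[(trimethylsilyl)oxy]chromane
Conditions: TMSCl, imidazole, CH2Cl2, 0 °C
Reagents that add atoms: chlorotrimethylsilane, C[Si](C)(C)Cl
Why: Silylation of the axial 3-hydroxyl gives the small silyl ether that TMSOTf-catalysed acetalization needs; the product is used without chromatography.

Step 11
Reactants: 11 (2S,3R)-3-[2,3-bis(benzyloxy)phenoxy]-3-[4-(benzyloxy)phenyl]-2-[(tert-butyldimethylsilyl)oxy]propanal (second portion); 15 (2R,3R,4S)-4,7,8-tris(benzyloxy)-2-[4-(benzyloxy)phenyl]-3-[(trimethylsilyl)oxy]chromane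
Product: 17 (2R,3R,4S)-7,8-bis(benzyloxy)-2-[4-(benzyloxy)phenyl]-3-[(tert-butyldimethylsilyl)oxy]-4-{[(2R,3R,4S)-4,7,8-tris(benzyloxy)-2-[4-(benzyloxy)phenyl]chroman-3-yl]oxy}chromane, via flavan-3-yl oxocarbenium triflate 16 (not isolated)
Conditions: TMSOTf (1.1 equiv), 2,6-di-tert-butyl-4-methylpyridine, 4 Å molecular sieves, CH2Cl2, −78 to −40 °C
Reagents that add atoms: none
Why: Proposed new method: TMSOTf should join aldehyde 11 and silyl ether 15 to a mixed silyl acetal that ionizes to the (E)-oxocarbenium ion 16, whose carbon is attacked by C4a of ring A (ortho to O1, para to the 7-benzyloxy group), after which the hindered pyridine takes up the ring proton. The closest known reaction types are the silyl-modified Sakurai reaction (aldehyde, alkoxysilane and π-nucleophile under TMSOTf) and acetal-initiated Friedel–Crafts cyclizations of the oxa-Pictet–Spengler kind. Ring C of the upper unit closes in a 6-exo-trig mode (the C=O+ bond stays outside the ring) through a chair-like transition state. The one new stereocenter, C4, is controlled by C2 and C3 of 11: with the 2-aryl group equatorial and the 3-silyloxy group axial, the C=O+ bond lies antiperiplanar to the C3–O bond (Cornforth-type arrangement), so the new C4–O bond should end trans to O3 and to the aryl group (4S); every transition state leading to the 3,4-cis isomer needs either a syn-diaxial aryl/alkoxy pair or nearly eclipsed C–O dipoles, and 3,4-trans is also the usual outcome when 2,3-cis-flavan-4-yl cations are captured. The step needs three selectivities: the TMS ether of 15 must react and not the TBS ether of 11 (secured by size); ring A must react only at C4a (its only free position ortho to O1); and the benzylic C4–O ethers must not ionize (secured by −78 °C, the buffered medium and the absence of a 5-oxygen on ring A).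

Step 12
Reactants: 17 (2R,3R,4S)-7,8-bis(benzyloxy)-2-[4-(benzyloxy)phenyl]-3-[(tert-butyldimethylsilyl)oxy]-4-{[(2R,3R,4S)-4,7,8-tris(benzyloxy)-2-[4-(benzyloxy)phenyl]chroman-3-yl]oxy}chromane
Product: 18 (2R,3R,4S)-7,8-bis(benzyloxy)-2-[4-(benzyloxy)phenyl]-4-{[(2R,3R,4S)-4,7,8-tris(benzyloxy)-2-[4-(benzyloxy)phenyl]chroman-3-yl]oxy}chroman-3-ol
Conditions: Bu4NF, AcOH, THF, rt to 40 °C
Reagents that add atoms: none
Why: Buffered fluoride desilylation removes the only silyl group without touching the inter-unit benzylic ether or any stereocenter.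

Step 13
Reactants: 18 (2R,3R,4S)-7,8-bis(benzyloxy)-2-[4-(benzyloxy)phenyl]-4-{[(2R,3R,4S)-4,7,8-tris(benzyloxy)-2-[4-(benzyloxy)phenyl]chroman-3-yl]oxy}chroman-3-ol
Product: 19 (2R,3R,4S)-2-(4-hydroxyphenyl)-4-{[(2R,3R,4S)-4,7,8-trihydroxy-2-(4-hydroxyphenyl)chroman-3-yl]oxy}chromane-3,7,8-triol (CNP0266687.1)
Conditions: H2 (1 atm), Pd/C, EtOAc–MeOH, rt, stopped after uptake of seven equivalents
Reagents that add atoms: none
Why: Hydrogenolysis of the seven O-benzyl groups under neutral conditions; the unhindered primary benzyl C–O bonds should be cleaved faster than the secondary C4–O bonds on the oxygenated A rings, and no stereocenter is touched.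

**Compound list**

1 | 2,3-dihydroxybenzaldehyde | O=Cc1cccc(O)c1O | starting material
2 | 2,3-bis(benzyloxy)benzaldehyde | O=Cc1cccc(OCc2ccccc2)c1OCc1ccccc1 | intermediate
3 | 2,3-bis(benzyloxy)phenyl formate | O=COc1cccc(OCc2ccccc2)c1OCc1ccccc1 | intermediate (not isolated)
4 | 2,3-bis(benzyloxy)phenol | Oc1cccc(OCc2ccccc2)c1OCc1ccccc1 | intermediate
5 | 4-(benzyloxy)benzaldehyde | O=Cc1ccc(OCc2ccccc2)cc1 | starting material
6 | ethyl 2-[bis(2-methylphenoxy)phosphoryl]acetate | CCOC(=O)CP(=O)(Oc1ccccc1C)Oc1ccccc1C | starting material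
7 | ethyl (2Z)-3-[4-(benzyloxy)phenyl]prop-2-enoate | CCOC(=O)/C=C\c1ccc(OCc2ccccc2)cc1 | intermediate
8 | ethyl (2S,3S)-3-[4-(benzyloxy)phenyl]oxirane-2-carboxylate | CCOC(=O)[C@H]1O[C@H]1c1ccc(OCc2ccccc2)cc1 | intermediate
9 | ethyl (2S,3R)-3-[2,3-bis(benzyloxy)phenoxy]-3-[4-(benzyloxy)phenyl]-2-hydroxypropanoate | CCOC(=O)[C@@H](O)[C@H](Oc1cccc(OCc2ccccc2)c1OCc1ccccc1)c1ccc(OCc2ccccc2)cc1 | intermediate
10 | ethyl (2S,3R)-3-[2,3-bis(benzyloxy)phenoxy]-3-[4-(benzyloxy)phenyl]-2-[(tert-butyldimethylsilyl)oxy]propanoate | CCOC(=O)[C@@H](O[Si](C)(C)C(C)(C)C)[C@H](Oc1cccc(OCc2ccccc2)c1OCc1ccccc1)c1ccc(OCc2ccccc2)cc1 | intermediate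
11 | (2S,3R)-3-[2,3-bis(benzyloxy)phenoxy]-3-[4-(benzyloxy)phenyl]-2-[(tert-butyldimethylsilyl)oxy]propanal | O=C[C@@H](O[Si](C)(C)C(C)(C)C)[C@H](Oc1cccc(OCc2ccccc2)c1OCc1ccccc1)c1ccc(OCc2ccccc2)cc1 | intermediate
12 | (E)-O-benzyl oxocarbenium triflate derived from 11 | C(c1ccccc1)Oc1ccc(cc1)[C@@H](Oc1cccc(OCc2ccccc2)c1OCc1ccccc1)[C@H](O[Si](C)(C)C(C)(C)C)/C=[O+]/Cc1ccccc1.[O-]S(=O)(=O)C(F)(F)F | intermediate (not isolated)
13 | (2R,3R,4S)-4,7,8-tris(benzyloxy)-2-[4-(benzyloxy)phenyl]-3-[(tert-butyldimethylsilyl)oxy]chromane | C(c1ccccc1)Oc1ccc(cc1)[C@H]1Oc2c(ccc(OCc3ccccc3)c2OCc2ccccc2)[C@H](OCc2ccccc2)[C@H]1O[Si](C)(C)C(C)(C)C | intermediate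
14 | (2R,3R,4S)-4,7,8-tris(benzyloxy)-2-[4-(benzyloxy)phenyl]chroman-3-ol | C(c1ccccc1)Oc1ccc(cc1)[C@H]1Oc2c(ccc(OCc3ccccc3)c2OCc2ccccc2)[C@H](OCc2ccccc2)[C@H]1O | intermediate
15 | (2R,3R,4S)-4,7,8-tris(benzyloxy)-2-[4-(benzyloxy)phenyl]-3-[(trimethylsilyl)oxy]chromane | C(c1ccccc1)Oc1ccc(cc1)[C@H]1Oc2c(ccc(OCc3ccccc3)c2OCc2ccccc2)[C@H](OCc2ccccc2)[C@H]1O[Si](C)(C)C | intermediate
16 | (E)-oxocarbenium triflate from 11 and 15 (lower flavan unit on the oxocarbenium oxygen through its C3) | C(c1ccccc1)Oc1ccc(cc1)[C@@H](Oc1cccc(OCc2ccccc2)c1OCc1ccccc1)[C@H](O[Si](C)(C)C(C)(C)C)/C=[O+]/[C@H]1[C@@H](c2ccc(OCc3ccccc3)cc2)Oc2c(ccc(OCc3ccccc3)c2OCc2ccccc2)[C@@H]1OCc1ccccc1.[O-]S(=O)(=O)C(F)(F)F | intermediate (not isolated)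
17 | (2R,3R,4S)-7,8-bis(benzyloxy)-2-[4-(benzyloxy)phenyl]-3-[(tert-butyldimethylsilyl)oxy]-4-{[(2R,3R,4S)-4,7,8-tris(benzyloxy)-2-[4-(benzyloxy)phenyl]chroman-3-yl]oxy}chromane | C(c1ccccc1)Oc1ccc(cc1)[C@H]1Oc2c(ccc(OCc3ccccc3)c2OCc2ccccc2)[C@H](O[C@H]2[C@@H](c3ccc(OCc4ccccc4)cc3)Oc3c(ccc(OCc4ccccc4)c3OCc3ccccc3)[C@@H]2OCc2ccccc2)[C@H]1O[Si](C)(C)C(C)(C)C | intermediate
18 | (2R,3R,4S)-7,8-bis(benzyloxy)-2-[4-(benzyloxy)phenyl]-4-{[(2R,3R,4S)-4,7,8-tris(benzyloxy)-2-[4-(benzyloxy)phenyl]chroman-3-yl]oxy}chroman-3-ol | C(c1ccccc1)Oc1ccc(cc1)[C@H]1Oc2c(ccc(OCc3ccccc3)c2OCc2ccccc2)[C@H](O[C@H]2[C@@H](c3ccc(OCc4ccccc4)cc3)Oc3c(ccc(OCc4ccccc4)c3OCc3ccccc3)[C@@H]2OCc2ccccc2)[C@H]1O | intermediate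
19 | (2R,3R,4S)-2-(4-hydroxyphenyl)-4-{[(2R,3R,4S)-4,7,8-trihydroxy-2-(4-hydroxyphenyl)chroman-3-yl]oxy}chromane-3,7,8-triol | Oc1ccc([C@H]2Oc3c(ccc(O)c3O)[C@H](O[C@H]3[C@@H](c4ccc(O)cc4)Oc4c(ccc(O)c4O)[C@@H]3O)[C@H]2O)cc1 | target

**Step count and risks**

Total step count: 13. Longest linear sequence: 11 steps (steps 3 to 13, from 5 to 19).

Steps most likely to fail:

First, step 11 (bears the label "Proposed new method:"). The silyl-activated aldehyde may cyclize onto ring A before the hindered silyl ether 15 has been incorporated, so that ring closure outruns the union of the two units; acetal exchange with the bulky partner may also be slow enough for the α-silyloxy aldehyde to epimerize. The fallback uses known chemistry, sets out from 10 and 14 and comes back to the route at 17; it fixes the lower unit to the future C4 before the ring is closed. Ester 10 is hydrolysed with Me3SnOH (1,2-dichloroethane, 70 °C, chosen to avoid β-elimination of the aryloxide) to (2S,3R)-3-[2,3-bis(benzyloxy)phenoxy]-3-[4-(benzyloxy)phenyl]-2-[(tert-butyldimethylsilyl)oxy]propanoic acid F1. Yamaguchi esterification with alcohol 14 (2,4,6-trichlorobenzoyl chloride, Et3N, DMAP) gives the (2R,3R,4S)-4,7,8-tris(benzyloxy)-2-[4-(benzyloxy)phenyl]chroman-3-yl ester of that acid F2. Reductive acetylation of the ester (iBu2AlH, −78 °C, then Ac2O, pyridine, DMAP) gives the corresponding α-acetoxy ether F3. Ionization of this isolated precursor with BF3·OEt2 and 2,6-di-tert-butyl-4-methylpyridine at −78 °C generates the same oxocarbenium ion, now without competition from a free aldehyde, and the Friedel–Crafts closure gives 17.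

Second, step 8 (bears the label "Proposed new method:"). Ring closure may occur on the silyl-activated aldehyde without uptake of the benzyloxy group, or the C4 ether may form without the expected control. The fallback uses known chemistry, sets out from 11 and comes back at 13. Intramolecular Friedel–Crafts hydroxyalkylation of the aldehyde with Me2AlCl (CH2Cl2, −78 °C) gives (2R,3R)-7,8-bis(benzyloxy)-2-[4-(benzyloxy)phenyl]-3-[(tert-butyldimethylsilyl)oxy]chroman-4-ol F4 as a mixture of C4 epimers. Acid-catalysed solvolysis in benzyl alcohol (pyridinium p-toluenesulfonate, CH2Cl2, rt) then passes through the flavan-4-yl cation, which is captured trans to O3 as is usual for 2,3-cis-flavans, to give 13.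

Third, step 5. The electron-rich benzylic C–O bond of the epoxide may ionize partly, so that inversion is lost and erythro material forms (it would lead to a 2,3-trans flavan); attack at C2 is a second possible leak. The fallback changes the substrate class to an epoxy alcohol, for which aryloxide opening at the benzylic carbon is well established; it sets out from 8 and comes back at 11. Ester 8 is reduced with NaBH4 (EtOH–THF, 0 °C) to [(2R,3S)-3-[4-(benzyloxy)phenyl]oxiran-2-yl]methanol F5. Opening with phenol 4 in aqueous NaOH at 70 °C gives (2R,3R)-3-[2,3-bis(benzyloxy)phenoxy]-3-[4-(benzyloxy)phenyl]propane-1,2-diol F6. Silylation (TBSCl, imidazole, DMF) gives the 1,2-bis(tert-butyldimethylsilyl) ether of this diol F7. Selective removal of the primary silyl group (HF·pyridine, pyridine–THF, 0 °C) gives (2R,3R)-3-[2,3-bis(benzyloxy)phenoxy]-3-[4-(benzyloxy)phenyl]-2-[(tert-butyldimethylsilyl)oxy]propan-1-ol F8. Dess–Martin oxidation (NaHCO3, CH2Cl2) then gives aldehyde 11.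

Further compounds
F1 | step 11 | (2S,3R)-3-[2,3-bis(benzyloxy)phenoxy]-3-[4-(benzyloxy)phenyl]-2-[(tert-butyldimethylsilyl)oxy]propanoic acid | OC(=O)[C@@H](O[Si](C)(C)C(C)(C)C)[C@H](Oc1cccc(OCc2ccccc2)c1OCc1ccccc1)c1ccc(OCc2ccccc2)cc1
F2 | step 11 | (2R,3R,4S)-4,7,8-tris(benzyloxy)-2-[4-(benzyloxy)phenyl]chroman-3-yl (2S,3R)-3-[2,3-bis(benzyloxy)phenoxy]-3-[4-(benzyloxy)phenyl]-2-[(tert-butyldimethylsilyl)oxy]propanoate | O=C([C@@H](O[Si](C)(C)C(C)(C)C)[C@H](Oc1cccc(OCc2ccccc2)c1OCc1ccccc1)c1ccc(OCc2ccccc2)cc1)O[C@H]1[C@@H](c2ccc(OCc3ccccc3)cc2)Oc2c(ccc(OCc3ccccc3)c2OCc2ccccc2)[C@@H]1OCc1ccccc1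
F3 | step 11 | α-acetoxy ether from F2 (acetal carbon as epimer mixture): (2S,3R)-3-[2,3-bis(benzyloxy)phenoxy]-3-[4-(benzyloxy)phenyl]-2-[(tert-butyldimethylsilyl)oxy]-1-{[(2R,3R,4S)-4,7,8-tris(benzyloxy)-2-[4-(benzyloxy)phenyl]chroman-3-yl]oxy}propyl acetate | CC(=O)OC([C@@H](O[Si](C)(C)C(C)(C)C)[C@H](Oc1cccc(OCc2ccccc2)c1OCc1ccccc1)c1ccc(OCc2ccccc2)cc1)O[C@H]1[C@@H](c2ccc(OCc3ccccc3)cc2)Oc2c(ccc(OCc3ccccc3)c2OCc2ccccc2)[C@@H]1OCc1ccccc1
F4 | step 8 | (2R,3R)-7,8-bis(benzyloxy)-2-[4-(benzyloxy)phenyl]-3-[(tert-butyldimethylsilyl)oxy]chroman-4-ol (C4 epimer mixture) | C(c1ccccc1)Oc1ccc(cc1)[C@H]1Oc2c(ccc(OCc3ccccc3)c2OCc2ccccc2)C(O)[C@H]1O[Si](C)(C)C(C)(C)C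
F5 | step 5 | [(2R,3S)-3-[4-(benzyloxy)phenyl]oxiran-2-yl]methanol | OC[C@H]1O[C@H]1c1ccc(OCc2ccccc2)cc1
F6 | step 5 | (2R,3R)-3-[2,3-bis(benzyloxy)phenoxy]-3-[4-(benzyloxy)phenyl]propane-1,2-diol | OC[C@@H](O)[C@H](Oc1cccc(OCc2ccccc2)c1OCc1ccccc1)c1ccc(OCc2ccccc2)cc1
F7 | step 5 | (2R,3R)-3-[2,3-bis(benzyloxy)phenoxy]-3-[4-(benzyloxy)phenyl]-1,2-bis[(tert-butyldimethylsilyl)oxy]propane | CC(C)(C)[Si](C)(C)OC[C@@H](O[Si](C)(C)C(C)(C)C)[C@H](Oc1cccc(OCc2ccccc2)c1OCc1ccccc1)c1ccc(OCc2ccccc2)cc1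
F8 | step 5 | (2R,3R)-3-[2,3-bis(benzyloxy)phenoxy]-3-[4-(benzyloxy)phenyl]-2-[(tert-butyldimethylsilyl)oxy]propan-1-ol | OC[C@@H](O[Si](C)(C)C(C)(C)C)[C@H](Oc1cccc(OCc2ccccc2)c1OCc1ccccc1)c1ccc(OCc2ccccc2)cc1
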